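**Retrosynthetic overview**

- Feature: ring A carbons C5, C6, C7 and C8, with the vicinal methoxy groups on C6 and C7, correspond to 2,3-dimethoxybutadiene, and the ring-fusion bond C4a=C8a is an alkene of a 4-pyranone, so ring A is annulated onto a finished pyranone.
- Target 14 ⇐ benzyl ether 13 ⇐ (DDQ) 5,8-dihydrochromone 12 ⇐ (decarboxylation–dehydrogenation of the allyl ester) cis-fused adduct 11.
- 11 ⇐ [4+2] cycloaddition of diene 10 across the ester-bearing alkene of allyl 4-oxopyran-3-carboxylate 9, forming C4a–C5 and C8–C8a.
- 9 ⇐ C-acylation of the γ-enolate of enaminone 3 (from 1 and 2) with acid chloride 7 (from 4), then acid-mediated closure of the pyranone.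
- Ring order: pendant arene (purchased) → pyranone ring (step 4) → ring A (step 5, aromatised in steps 6 and 7).

Key step: step 5

Remark: the target has no stereocentre. Adduct 11 is carried as the racemic cis diastereomer, because both of its stereocentres are removed in steps 6 and 7; the alkene geometry of enaminones 3 and 8 is likewise without consequence. Chromone numbering (O1, C2, C3, C4, C4a, C5–C8, C8a) is used for the bicyclic compounds.

**Route**

Step 1
Reactants: 1 allyl acetoacetate; 2 N,N-dimethylformamide dimethyl acetal
Product: 3 allyl 2-[(dimethylamino)methylidene]-3-oxobutanoate (E/Z mixture)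
Conditions: 2 (1.2 equiv), neat, rt to 60 °C; volatiles removed in vacuo
Reagents that add atoms: none
Why: Aminomethylenation (Knoevenagel-type condensation) of the doubly activated C2 methylene of the β-keto ester with the amide acetal should proceed cleanly, driven by loss of two molecules of methanol.

Step 2
Reactants: 4 3-(3-hydroxy-4-methoxyphenyl)propanoic acid
Product: 6 3-[3-(benzyloxy)-4-methoxyphenyl]propanoic acid, via benzyl ester 5 (not isolated)
Conditions: BnBr (2.3 equiv), K2CO3 (3 equiv), DMF, 60 °C; then 2 M aq NaOH, MeOH, 60 °C; then aq HCl to pH 2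
Reagents that add atoms: benzyl bromide, BrCc1ccccc1; sodium hydroxide, [Na+].[OH-]
Why: Williamson O-benzylation of the phenoxide (the carboxylate is benzylated as well) followed by saponification of the benzyl ester in the same pot should leave only the aryl benzyl ether, which shields the phenol from the amide base, the acid chloride and DDQ used later.

Step 3
Reactants: 6 3-[3-(benzyloxy)-4-methoxyphenyl]propanoic acid
Product: 7 3-[3-(benzyloxy)-4-methoxyphenyl]propanoyl chloride
Conditions: (COCl)2 (1.3 equiv), DMF (cat.), CH2Cl2, 0 °C to rt; concentrated and used crude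
Reagents that add atoms: oxalyl chloride, ClC(=O)C(=O)Cl
Why: Vilsmeier-type chlorination of the carboxylic acid with oxalyl chloride and catalytic DMF gives the acid chloride with only volatile by-products and leaves both ethers untouched.

Step 4
Reactants: 3 allyl 2-[(dimethylamino)methylidene]-3-oxobutanoate; 7 3-[3-(benzyloxy)-4-methoxyphenyl]propanoyl chloride
Product: 9 allyl 6-{2-[3-(benzyloxy)-4-methoxyphenyl]ethyl}-4-oxo-4H-pyran-3-carboxylate, via diketo enaminone 8 (not isolated)
Conditions: LiN(SiMe3)2 (2.5 equiv) added to 3 and 7 in THF, −78 °C; then 3 M aq HCl, Et2O, rt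
Reagents that add atoms: none
Why: Deprotonation of the methyl ketone gives a γ-dienolate that undergoes Claisen-type C-acylation by the acid chloride (the excess base also absorbs the more acidic diketone product), and on acidification the enol oxygen of the new ketone adds to the aminomethylene carbon and expels dimethylamine (addition–elimination) to close the 4-pyranone.

Step 5
Reactants: 9 allyl 6-{2-[3-(benzyloxy)-4-methoxyphenyl]ethyl}-4-oxo-4H-pyran-3-carboxylate; 10 2,3-dimethoxybuta-1,3-diene
Product: 11 racemic cis-fused allyl 2-{2-[3-(benzyloxy)-4-methoxyphenyl]ethyl}-6,7-dimethoxy-4-oxo-5,8-dihydro-8aH-chromene-4a-carboxylate (ester at C4a and hydrogen at C8a on the same face; the drawn enantiomer is 4aR,8aR)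
Conditions: 10 (4 equiv), BHT (cat.), PhMe, sealed tube, 130 °C
Reagents that add atoms: none
Why: Diels–Alder reaction: the pyranone C2=C3 bond (C8a=C4a in chromone numbering) is conjugated to both the C4 ketone and the ester, so it should serve as a normal-demand dienophile toward the electron-rich diene in a concerted suprafacial [4+2] cycloaddition, the reaction type known for 3-alkoxycarbonyl- and 3-cyano-chromones and 4-pyranones with oxygenated dienes. Ring A closes by intermolecular [4+2] annulation, with C4a–C5 and C8–C8a formed together from the s-cis diene. The stereocentres C4a and C8a should arise with cis ring fusion because both bonds form on one face of the alkene; the adduct is racemic and both centres are erased in steps 6 and 7. Site selectivity between the two pyranone alkenes is required and is secured because only C2=C3 is doubly activated and unsubstituted at its oxygen-bearing carbon, whereas C5=C6 is singly activated and carries the side chain. The symmetric diene raises no regiochemical question, and the quaternary C4a prevents retro-oxa-Michael opening of the adduct.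

Step 6
Reactants: 11 racemic cis-fused allyl 2-{2-[3-(benzyloxy)-4-methoxyphenyl]ethyl}-6,7-dimethoxy-4-oxo-5,8-dihydro-8aH-chromene-4a-carboxylate
Product: 12 2-{2-[3-(benzyloxy)-4-methoxyphenyl]ethyl}-6,7-dimethoxy-5,8-dihydro-4H-chromen-4-one
Conditions: Pd(OAc)2 (5 mol %), 1,2-bis(diphenylphosphino)ethane (5 mol %), MeCN, reflux
Reagents that add atoms: none
Why: Tsuji decarboxylation–dehydrogenation: Pd(OAc)2 is reduced in situ to zerovalent palladium, which ionises the allyl ester, the carboxylate loses CO2 to give an allylpalladium enolate at C4a, and β-hydride elimination of the C8a hydrogen (favoured over reductive allylation in refluxing MeCN at low phosphine loading) should restore the 4-pyranone with release of propene.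

Step 7
Reactants: 12 2-{2-[3-(benzyloxy)-4-methoxyphenyl]ethyl}-6,7-dimethoxy-5,8-dihydro-4H-chromen-4-one
Product: 13 2-{2-[3-(benzyloxy)-4-methoxyphenyl]ethyl}-6,7-dimethoxy-4H-chromen-4-one
Conditions: DDQ (1.1 equiv), 1,4-dioxane, rt
Reagents that add atoms: none
Why: DDQ dehydrogenation of the 1,4-cyclohexadiene ring (hydride abstraction from the allylic, enol-ether-activated C5 or C8 position, then proton loss) is driven by formation of aromatic ring A and should be much faster at room temperature than oxidation of the aryl benzyl ether or the ArCH2CH2 chain.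

Step 8
Reactants: 13 2-{2-[3-(benzyloxy)-4-methoxyphenyl]ethyl}-6,7-dimethoxy-4H-chromen-4-one
Product: 14 2-[2-(3-hydroxy-4-methoxyphenyl)ethyl]-6,7-dimethoxy-4H-chromen-4-one (CNP0303336.0)
Conditions: H2 (1 atm), 10% Pd/C, EtOAc–MeOH, rt; stopped after one equivalent of H2
Reagents that add atoms: none
Why: Catalytic hydrogenolysis of the aryl benzyl ether over palladium on carbon should free the phenol, while the chromone C2=C3 bond and the methyl ethers are not reduced under these mild conditions.

**Compound list**

1 | allyl acetoacetate (prop-2-en-1-yl 3-oxobutanoate) | CC(=O)CC(=O)OCC=C | starting material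
2 | N,N-dimethylformamide dimethyl acetal | COC(OC)N(C)C | starting material
3 | allyl 2-[(dimethylamino)methylidene]-3-oxobutanoate (E/Z mixture) | CC(=O)C(=CN(C)C)C(=O)OCC=C | intermediate
4 | 3-(3-hydroxy-4-methoxyphenyl)propanoic acid | COc1ccc(CCC(=O)O)cc1O | starting material
5 | benzyl 3-[3-(benzyloxy)-4-methoxyphenyl]propanoate (formed in the flask, not isolated) | COc1ccc(CCC(=O)OCc2ccccc2)cc1OCc1ccccc1 | intermediate
6 | 3-[3-(benzyloxy)-4-methoxyphenyl]propanoic acid | COc1ccc(CCC(=O)O)cc1OCc1ccccc1 | intermediate
7 | 3-[3-(benzyloxy)-4-methoxyphenyl]propanoyl chloride | COc1ccc(CCC(=O)Cl)cc1OCc1ccccc1 | intermediate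
8 | allyl 7-[3-(benzyloxy)-4-methoxyphenyl]-2-[(dimethylamino)methylidene]-3,5-dioxoheptanoate (formed in the flask, not isolated) | C=CCOC(=O)C(=CN(C)C)C(=O)CC(=O)CCc1ccc(OC)c(OCc2ccccc2)c1 | intermediate
9 | allyl 6-{2-[3-(benzyloxy)-4-methoxyphenyl]ethyl}-4-oxo-4H-pyran-3-carboxylate | C=CCOC(=O)C1=COC(CCc2ccc(OC)c(OCc3ccccc3)c2)=CC1=O | intermediate
10 | 2,3-dimethoxybuta-1,3-diene | C=C(OC)C(OC)=C | starting material
11 | racemic cis-fused allyl 2-{2-[3-(benzyloxy)-4-methoxyphenyl]ethyl}-6,7-dimethoxy-4-oxo-5,8-dihydro-8aH-chromene-4a-carboxylate (4aR,8aR enantiomer drawn) | C=CCOC(=O)[C@]12CC(OC)=C(OC)C[C@H]1OC(CCc1ccc(OC)c(OCc3ccccc3)c1)=CC2=O | intermediate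
12 | 2-{2-[3-(benzyloxy)-4-methoxyphenyl]ethyl}-6,7-dimethoxy-5,8-dihydro-4H-chromen-4-one | O=C1C=C(CCc2ccc(OC)c(OCc3ccccc3)c2)OC2=C1CC(OC)=C(OC)C2 | intermediate
13 | 2-{2-[3-(benzyloxy)-4-methoxyphenyl]ethyl}-6,7-dimethoxy-4H-chromen-4-one | COc1ccc(CCc2cc(=O)c3cc(OC)c(OC)cc3o2)cc1OCc1ccccc1 | intermediate
14 | 2-[2-(3-hydroxy-4-methoxyphenyl)ethyl]-6,7-dimethoxy-4H-chromen-4-one | COc1ccc(CCc2cc(=O)c3cc(OC)c(OC)cc3o2)cc1O | target

**Step count**

Total steps: 8. Longest linear sequence: 7 steps (steps 2 to 8, from 4); step 1 is a one-step branch that joins at step 4.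

**Steps most likely to fail**

1. Step 5 (Diels–Alder). The cycloaddition may be sluggish because the pyranone alkene has aromatic-like stabilisation. Competing processes are polymerisation of the diene, an inverse-demand hetero-Diels–Alder reaction of the keto-ester oxadiene with one enol-ether double bond of the diene, and hydrolysis of the enol ethers of the adduct by adventitious acid. Chelating activation with anhydrous ZnCl2 in CH2Cl2 at room temperature is the first adjustment. The fallback proper gives up the de novo construction of ring A and uses a preformed ring A. It sets out from acid chloride 7, which acylates commercial 1-(2-hydroxy-4,5-dimethoxyphenyl)ethanone (CC(=O)c1cc(OC)c(OC)cc1O) in pyridine to give the aryl ester 2-acetyl-4,5-dimethoxyphenyl 3-[3-(benzyloxy)-4-methoxyphenyl]propanoate F1. Baker–Venkataraman rearrangement (KO-t-Bu, THF, 0 °C to rt) then gives the diketone 5-[3-(benzyloxy)-4-methoxyphenyl]-1-(2-hydroxy-4,5-dimethoxyphenyl)pentane-1,3-dione F2. Cyclodehydration (conc. HCl, AcOH, 80 °C) closes the pyranone ring, and the route is rejoined at 13, before step 8.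

2. Step 6 (decarboxylation–dehydrogenation). Reductive elimination of the allylpalladium enolate may outrun β-hydride elimination and install an allyl group at C4a, which blocks aromatisation. The fallback removes the ester reductively and leaves all of the dehydrogenation to the oxidant. It sets out from 11, which is treated with Pd(OAc)2, PPh3 and HCO2H–Et3N in THF at rt, so that formate delivers hydride to the allyl group and the β-keto acid decarboxylates. This gives 2-{2-[3-(benzyloxy)-4-methoxyphenyl]ethyl}-6,7-dimethoxy-4a,5,8,8a-tetrahydro-4H-chromen-4-one F3, whose ring-fusion configuration is of no consequence. DDQ (2.2 equiv) in 1,4-dioxane at 80 °C should then remove four hydrogens from ring A, and the route is rejoined at 13, bypassing 12.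

3. Step 4 (acylation and pyranone closure). The enolisable acid chloride may be converted into a ketene, or may N-acylate the silylamide base, faster than it C-acylates the dienolate; this would consume 7 and return 3. The fallback forms the same carbon–carbon bond by aldol addition and adjusts the oxidation level afterwards. It sets out from 7, which is reduced with LiAlH(O-t-Bu)3 in THF at −78 °C to 3-[3-(benzyloxy)-4-methoxyphenyl]propanal F4. The lithium dienolate of 3 (LiN(SiMe3)2, THF, −78 °C) is added to this aldehyde to give racemic allyl 7-[3-(benzyloxy)-4-methoxyphenyl]-2-[(dimethylamino)methylidene]-5-hydroxy-3-oxoheptanoate F5. Oxidation with Dess–Martin periodinane in CH2Cl2 gives 8, which is closed with 3 M aq HCl in Et2O as in step 4, and the route is rejoined at 9.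

**Further compounds**

F1 | step 5 | 2-acetyl-4,5-dimethoxyphenyl 3-[3-(benzyloxy)-4-methoxyphenyl]propanoate | CC(=O)c1cc(OC)c(OC)cc1OC(=O)CCc1ccc(OC)c(OCc2ccccc2)c1
F2 | step 5 | 5-[3-(benzyloxy)-4-methoxyphenyl]-1-(2-hydroxy-4,5-dimethoxyphenyl)pentane-1,3-dione | COc1cc(O)c(cc1OC)C(=O)CC(=O)CCc1ccc(OC)c(OCc2ccccc2)c1
F3 | step 6 | 2-{2-[3-(benzyloxy)-4-methoxyphenyl]ethyl}-6,7-dimethoxy-4a,5,8,8a-tetrahydro-4H-chromen-4-one (ring-fusion epimers, configuration not defined) | O=C1C=C(CCc2ccc(OC)c(OCc3ccccc3)c2)OC2CC(OC)=C(OC)CC12
F4 | step 4 | 3-[3-(benzyloxy)-4-methoxyphenyl]propanal | COc1ccc(CCC=O)cc1OCc1ccccc1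
F5 | step 4 | allyl 7-[3-(benzyloxy)-4-methoxyphenyl]-2-[(dimethylamino)methylidene]-5-hydroxy-3-oxoheptanoate (racemic) | C=CCOC(=O)C(=CN(C)C)C(=O)CC(O)CCc1ccc(OC)c(OCc2ccccc2)c1
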